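The epoxide oxygen on C1/C6, the benzoate oxygen on C2 and the hydroxyl on C3 all lie on one face of the cyclohexene. That face is the exo face of a 7-oxabicyclo[2.2.1]heptene whose oxygen bridges C2 and C5 and whose alkene is C1=C6. Everything therefore rests on disconnecting C2–C3 and C4–C5: a catalytic asymmetric Diels–Alder reaction between furan-3-ylmethyl benzoate, which already carries the C7 ester, and 2-bromoacrolein closes the carbocycle, delivers the C2 oxygen as the bridge and sets the absolute configuration in one operation. Exo epoxidation, exo oxygenation of C3 and cleavage of the C5–O bond then complete the target.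

Key step: step 3

Remark on locants: the ring carbons keep the target locants C1–C6 in every intermediate and C7 is the exocyclic CH2 carbon; in the bicycles the oxygen bridge joins C2 and C5, and exo means the face of that bridge.

Assumption on the catalyst: the oxazaborolidinone from N-tosyl-(S)-tryptophan is taken to expose the same face of 2-bromoacrolein as it does towards cyclopentadiene, which corresponds to 7 as drawn; should the adduct prove antipodal, the catalyst from (R)-tryptophan is used instead.

Remark on protecting groups: the C7 benzoate is kept from the start because it is an ester of the target, so every later step is chosen to be non-basic.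

Step 1
Reactants: 1 furan-3-ylmethanol; 2 benzoyl chloride
Product: 3 furan-3-ylmethyl benzoate
Conditions: BzCl, Et3N, DMAP (cat.), CH2Cl2, 0 °C → rt
Reagents that add atoms: benzoyl chloride (2), ClC(=O)c1ccccc1
Why: DMAP-catalysed acyl transfer (esterification) to a primary alcohol is routine, and a 3-furylmethyl position, unlike a 2-furylmethyl one, does not ionise under these non-acidic conditions.

Step 2
Reactants: 4 acrolein
Product: 6 2-bromoacrolein, via 2,3-dibromopropanal 5 (not isolated)
Conditions: Br2, CH2Cl2, −78 °C; then Et3N, −78 → 0 °C; distilled, used fresh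
Reagents that add atoms: bromine, BrBr
Why: Electrophilic addition of bromine to the alkene followed by E2 loss of HBr from the acidic α-position (bromination–dehydrobromination) is the standard preparation of this 2-haloenal.

Step 3
Reactants: 3 furan-3-ylmethyl benzoate (1.5 equiv); 6 2-bromoacrolein
Product: 7 cycloadduct with C2–O–C5 bridge, C1=C6 alkene carrying C7H2OBz on C1, C3H2, and C4 bearing exo-CHO and endo-Br
Conditions: (S)-2-butyl-4-(indol-3-ylmethyl)-3-(p-tolylsulfonyl)-1,3,2-oxazaborolidin-5-one (10 mol%), CH2Cl2, −78 °C; cold NaHCO3 quench, crude used at once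
Reagents that add atoms: none
Why: The boron Lewis acid binds the formyl oxygen of s-cis 6 and lowers its LUMO, so that a concerted but asynchronous normal-demand [4+2] cycloaddition ensues in which the CH2 terminus bonds ahead of the bromine-bearing carbon, forming C2–C3 and C4–C5. The closest known reaction is the oxazaborolidinone-catalysed enantioselective Diels–Alder addition of 2-bromoacrolein to furan itself, to which the 3-substituent is the only extension. The six-membered carbocycle C1–C6 is closed by intermolecular suprafacial [4+2] closure, the furan oxygen becoming the C2–O–C5 bridge. C4 is set by the dienophile face that the indole-shielded catalyst leaves open, and C2 and C5 follow from C4 through the formyl-exo, bromine-endo transition state that 2-haloacroleins prefer. Three selectivities are needed: para regiochemistry, secured by the larger HOMO coefficient at the furan α-carbon next to the side chain and by the bulky quaternary terminus bonding at the unhindered α-carbon; face selection, secured by the catalyst; and the formyl-exo mode, which is not cosmetic because an endo-formyl adduct made on the same dienophile face carries the mirror-image bicycle and would give ent-12 once C4 becomes trigonal, so that this epimer is removed at 8 or 9. The reaction and work-up are kept cold because furan adducts revert.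

Step 4
Reactants: 7 cycloadduct bromo aldehyde (crude)
Product: 8 bromo acid (C4 exo-CO2H, endo-Br; alkene and bridge unchanged)
Conditions: NaClO2, NaH2PO4, 2-methyl-2-butene, t-BuOH/H2O, 0 °C
Reagents that add atoms: sodium chlorite, [Na+].[O-]Cl=O
Why: Pinnick oxidation converts the non-enolisable α-bromo aldehyde into the acid in the cold without touching the alkene, because 2-methyl-2-butene scavenges the hypochlorous acid, and the acid can be purified by extraction and crystallisation to remove regioisomer and C4 epimer, while no stereocentre changes.

Step 5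
Reactants: 8 bromo acid
Product: 9 epoxy bromo acid (exo 1,6-epoxide, C7H2OBz endo on C1)
Conditions: DMDO (acetone), CH2Cl2, 0 °C → rt
Reagents that add atoms: dimethyldioxirane, CC1(C)OO1
Why: Dioxirane epoxidation (electrophilic oxygen transfer) of the strained C1=C6 alkene occurs on the exo face, as is the rule for 7-oxanorbornenes whose endo face is screened by the C3–C4 bridge, which sets C1 and C6 cis to the C2 oxygen and removes the alkene needed for cycloreversion.

Step 6
Reactants: 9 epoxy bromo acid
Product: 12 epoxy ketone (C4=O, C3H2), via acyl azide 10 (not isolated), via bromo isocyanate 11 (not isolated)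
Conditions: DPPA, Et3N, PhMe, rt → 80 °C; then AcOH/H2O, 50 °C
Reagents that add atoms: water, O; diphenylphosphoryl azide, [N-]=[N+]=NP(=O)(Oc1ccccc1)Oc1ccccc1 (its nitrogen stays only in 10 and 11)
Why: Curtius rearrangement with retention gives an α-bromo isocyanate whose hydrolysis (carbamic acid, loss of CO2, α-bromo amine, iminium ion) unmasks the C4 ketone, the classical way of turning the α-halo acid of a ketene-equivalent Diels–Alder adduct into a ketone, under acidic conditions that spare the benzoate and the exo epoxide, and no new stereocentre arises because C4 becomes trigonal.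

Step 7
Reactants: 12 epoxy ketone
Product: 13 silyl enol ether (C3=C4, OTBS on C4)
Conditions: TBSOTf, Et3N, CH2Cl2, −78 → 0 °C
Reagents that add atoms: tert-butyldimethylsilyl triflate, CC(C)(C)[Si](C)(C)OS(=O)(=O)C(F)(F)F
Why: Soft enolisation with a silyl triflate and an amine (silyl enol ether formation) can only run toward C3 because C5 is a bridgehead (Bredt's rule), and in the cold the enol ether forms faster than E1cB loss of the bridge oxygen from C2.

Step 8
Reactants: 13 silyl enol ether
Product: 15 C3 exo-silyloxy ketone, via silyloxy oxirane 14 (not isolated)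
Conditions: mCPBA (1.1 equiv), CH2Cl2, −20 °C → rt
Reagents that add atoms: 3-chloroperbenzoic acid, OOC(=O)c1cccc(Cl)c1
Why: In this Rubottom oxidation the peracid epoxidises the electron-rich enol ether on the exo face (the endo face is blocked by the C1–C6 bridge and its endo C7H2OBz group), and acid-promoted opening of the silyloxy oxirane with 1,4-silyl shift delivers the C3 oxygen exo and already silylated, cis to the bridge and epoxide oxygens.

Step 9
Reactants: 15 C3 exo-silyloxy ketone
Product: 18 allylic alcohol (C4=C5, free C2–OH, C3–OTBS, 1,6-epoxide, all oxygens cis), via hydrazone 16 (not isolated), via alkenyl diazene 17 (not isolated)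
Conditions: N2H4·H2O (1.5 equiv), AcOH (3 equiv), EtOH, 0 °C → rt
Reagents that add atoms: hydrazine hydrate, NN.O (its nitrogen stays only in 16 and 17 and leaves as N2)
Why: Proposed new method: the hydrazone of the C4 ketone pushes electron density from its terminal nitrogen through C4=N into the σ* orbital of the strained, acid-activated C5–O bond, so that the bridge opens to an alkenyl diazene which loses N2 and leaves C4(H)=C5(H) and the free C2 hydroxyl, while the C3 silyloxy group should stay because its loss would create a more strained bicyclic alkene; the closest known reactions are the Wharton transposition of α,β-epoxy ketones and the Kishner–Leonard eliminative reduction of α-alkoxy ketones, neither of which has been run on a 7-oxanorbornanone bridge under buffered conditions, and no stereocentre is formed or touched.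

Step 10
Reactants: 18 allylic alcohol; 2 benzoyl chloride
Product: 19 dibenzoate silyl ether (C2–OBz, C7–OBz, C3–OTBS)
Conditions: BzCl, pyridine, DMAP (cat.), CH2Cl2, 0 °C → rt
Reagents that add atoms: benzoyl chloride (2), ClC(=O)c1ccccc1
Why: DMAP-catalysed acylation of the only free hydroxyl places the benzoate on O2 unambiguously because O3 is silylated, and it would also re-esterify any O7 unmasked by hydrazine in step 9.

Step 11
Reactants: 19 dibenzoate silyl ether
Product: 20 target, [(1S,2R,3R,6S)-2-(benzoyloxy)-3-hydroxy-7-oxabicyclo[4.1.0]hept-4-en-1-yl]methyl benzoate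
Conditions: TBAF, AcOH (1:1), THF, 0 °C → rt
Reagents that add atoms: none
Why: Fluoride cleavage of the Si–O bond (silyl ether deprotection) is buffered with acetic acid so that the C3 alkoxide is protonated before the cis benzoate can migrate from O2 to O3 and the vinyl epoxide meets neither base nor strong acid, and no stereocentre is touched.

Compound list

1 | furan-3-ylmethanol | OCc1ccoc1 | starting material
2 | benzoyl chloride | ClC(=O)c1ccccc1 | starting material
3 | furan-3-ylmethyl benzoate | O=C(OCc1ccoc1)c1ccccc1 | intermediate
4 | acrolein | C=CC=O | starting material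
5 | 2,3-dibromopropanal (racemic) | O=CC(Br)CBr | intermediate
6 | 2-bromoacrolein | C=C(Br)C=O | intermediate
7 | [(1R,4R,5R)-5-bromo-5-formyl-7-oxabicyclo[2.2.1]hept-2-en-2-yl]methyl benzoate (C4 exo-CHO, endo-Br) | O=C(OCC1=C[C@H]2O[C@@H]1C[C@]2(Br)C=O)c1ccccc1 | intermediate
8 | (1R,2R,4R)-5-(benzoyloxymethyl)-2-bromo-7-oxabicyclo[2.2.1]hept-5-ene-2-carboxylic acid (C4 exo-CO2H, endo-Br) | O=C(OCC1=C[C@H]2O[C@@H]1C[C@]2(Br)C(=O)O)c1ccccc1 | intermediate
9 | exo 1,6-epoxide of 8 (epoxide oxygen syn to the bridge, C7H2OBz endo) | O=C(OC[C@]12O[C@H]1[C@H]3O[C@@H]2C[C@]3(Br)C(=O)O)c1ccccc1 | intermediate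
10 | acyl azide of 9 (C4 exo-CON3, endo-Br) | O=C(OC[C@]12O[C@H]1[C@H]3O[C@@H]2C[C@]3(Br)C(=O)N=[N+]=[N-])c1ccccc1 | intermediate
11 | C4 bromo isocyanate (exo-NCO, endo-Br, exo 1,6-epoxide) | O=C(OC[C@]12O[C@H]1[C@H]3O[C@@H]2C[C@]3(Br)N=C=O)c1ccccc1 | intermediate
12 | epoxy ketone (C4=O, C3H2, exo 1,6-epoxide, C2–O–C5 bridge) | O=C(OC[C@]12O[C@H]1[C@H]3O[C@@H]2CC3=O)c1ccccc1 | intermediate
13 | tert-butyldimethylsilyl enol ether of 12 (C3=C4) | O=C(OC[C@]12O[C@H]1[C@H]3O[C@@H]2C=C3O[Si](C)(C)C(C)(C)C)c1ccccc1 | intermediate
14 | exo 3,4-epoxide of 13 (OTBS endo on C4) | O=C(OC[C@]12O[C@H]1[C@H]3O[C@@H]2[C@@H]2O[C@]32O[Si](C)(C)C(C)(C)C)c1ccccc1 | intermediate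
15 | C3 exo-(tert-butyldimethylsilyloxy) C4 ketone (epoxide, bridge and C3 oxygens all exo) | O=C(OC[C@]12O[C@H]1[C@H]3O[C@@H]2[C@H](O[Si](C)(C)C(C)(C)C)C3=O)c1ccccc1 | intermediate
16 | C4 hydrazone of 15 | O=C(OC[C@]12O[C@H]1[C@H]3O[C@@H]2[C@H](O[Si](C)(C)C(C)(C)C)C3=NN)c1ccccc1 | intermediate
17 | ring-opened alkenyl diazene (C4=C5 with N=NH on C4, C2–OH, C3–OTBS, 1,6-epoxide, oxygens all cis) | O=C(OC[C@]12O[C@H]1C=C(N=N)[C@@H](O[Si](C)(C)C(C)(C)C)[C@H]2O)c1ccccc1 | intermediate
18 | [2-hydroxy-3-(tert-butyldimethylsilyloxy)-7-oxabicyclo[4.1.0]hept-4-en-1-yl]methyl benzoate, epoxide O, O2 and O3 all cis | O=C(OC[C@]12O[C@H]1C=C[C@@H](O[Si](C)(C)C(C)(C)C)[C@H]2O)c1ccccc1 | intermediate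
19 | O2-benzoate of 18 | O=C(OC[C@]12O[C@H]1C=C[C@@H](O[Si](C)(C)C(C)(C)C)[C@H]2OC(=O)c1ccccc1)c1ccccc1 | intermediate
20 | [(1S,2R,3R,6S)-2-(benzoyloxy)-3-hydroxy-7-oxabicyclo[4.1.0]hept-4-en-1-yl]methyl benzoate | O=C(OC[C@]12O[C@H]1C=C[C@@H](O)[C@H]2OC(=O)c1ccccc1)c1ccccc1 | target

Total steps: 11. Longest linear sequence: 10 steps (steps 1 and 3–11, from furan-3-ylmethanol); step 2 is a one-step side branch.

Steps most likely to fail

1. Step 9 (proposed method). The C5–O bond may fail to ionise under buffered conditions so that the hydrazone merely persists, the C3 silyloxy group may be expelled instead of the bridge oxygen, or hydrazine may attack the benzoate. The fallback is a Boord-type reductive β-elimination, all known chemistry, setting out from 15. NaBH4 (MeOH, −20 °C) reduces the ketone to the C4 endo alcohol F1. I2, PPh3 and imidazole (toluene, 80 °C) convert it with inversion into the C4 exo iodide F2. Zn dust with NH4Cl in EtOH (50 °C) then inserts into the C–I bond and expels the bridge alkoxide from C5, which returns the route at 18. The configuration at C4 is irrelevant to this last operation.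

2. Step 3. Face selection or turnover may suffer if the ester and the product aldehyde compete for boron, the para preference may be weak, an endo-formyl adduct may form, and the adduct may revert on warming. The fallback gives up catalytic asymmetric induction for classical resolution and sets out from 3 and 6. BF3·OEt2 (CH2Cl2, −78 °C) gives 7 together with its mirror image ent-7 F3. Oxidation as in step 4 gives 8 and its mirror image ent-8 F4. Crystallisation with 1-phenylethylamine (the enantiomer whose salt of the wanted acid is less soluble) gives the 1-phenylethylammonium salt of 8 F5, and aqueous KHSO4 releases 8, where the route is rejoined. The salt crystallisation also offers a handle for removing the regioisomer and the C4 epimer.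

3. Step 8. Excess peracid may bring about Baeyer–Villiger oxidation of the strained ketone, and the silyl group may be lost from the oxocarbenium intermediate so that silylated and free ketol form side by side. The fallback replaces the enol ether–peracid sequence by direct enolate oxidation and sets out from 12. KHMDS (THF, −78 °C) gives the potassium enolate F6, which 2-(phenylsulfonyl)-3-phenyloxaziridine hydroxylates on the exo face to the C3 exo-hydroxy ketone F7. TBSOTf and 2,6-lutidine (CH2Cl2, −78 °C) then give 15.

Further compounds

F1 | step 9 | C4 endo alcohol from 15 (C3 exo-OTBS, exo 1,6-epoxide) | O=C(OC[C@]12O[C@H]1[C@H]3O[C@@H]2[C@H](O[Si](C)(C)C(C)(C)C)[C@H]3O)c1ccccc1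
F2 | step 9 | C4 exo iodide | O=C(OC[C@]12O[C@H]1[C@H]3O[C@@H]2[C@H](O[Si](C)(C)C(C)(C)C)[C@@H]3I)c1ccccc1
F3 | step 3 | ent-7 | O=C(OCC1=C[C@@H]2O[C@H]1C[C@@]2(Br)C=O)c1ccccc1
F4 | step 3 | ent-8 | O=C(OCC1=C[C@@H]2O[C@H]1C[C@@]2(Br)C(=O)O)c1ccccc1
F5 | step 3 | 1-phenylethylammonium salt of 8 (one amine enantiomer, its stereocentre left unspecified in the SMILES) | O=C(OCC1=C[C@H]2O[C@@H]1C[C@]2(Br)C(=O)[O-])c1ccccc1.CC([NH3+])c1ccccc1
F6 | step 8 | potassium enolate of 12 | O=C(OC[C@]12O[C@H]1[C@H]3O[C@@H]2C=C3[O-])c1ccccc1.[K+]
F7 | step 8 | C3 exo-hydroxy ketone | O=C(OC[C@]12O[C@H]1[C@H]3O[C@@H]2[C@H](O)C3=O)c1ccccc1
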